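The trap here is to take a flat total for a finished reaction: in the zeta run the products sum to 24.2% at 10.0 h and 22.9% at 30.0 h, yet target falls from 13.6% to 7.0% between those readings.

| flask | starting material | partner | remark | time |
|---|---|---|---|---|
| zeta | 0.40 M | 0.80 M | run made earlier |  |
| alpha | 0.40 M | 1.1 M | run made earlier |  |
| gamma | 0.40 M | 1.8 M | run made earlier |  |
| theta | 0.60 M | 0.80 M | run made earlier |  |
| summer | 0.40 M | 0.800 M | plug flow through a tube for 50 h, no back-mixing | 50 h |
| dawn | 0.40 M | 0.800 M | everything together in a closed stirred flask, run for 50 h | 50 h |
| autumn | 0.40 M | 0.800 M | a single well-mixed tank run continuously and read at steady state, 50 h in it on average |  |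
| spring | 0.40 M (fed, over 50.0 h) | 0.800 M | all but starting material at the start; starting material goes in evenly over 50.0 h, the run ends at 50 h | 50 h |

- zeta (time / h: target / %, isomer of the product / %, side product / %): 2.50: 11.0, 4.6, 1.1; 4.00: 11.8, 7.3, 3.0; 6.00: 10.7, 7.4, 1.3; 10.0: 13.6, 7.7, 2.9; 20.0: 9.6, 10.7, 3.6; 30.0: 7.0, 12.5, 3.4
- alpha (time / h: target / %, isomer of the product / %, side product / %): 2.50: 13.2, 7.8, 2.7; 4.00: 14.5, 9.2, 0.7; 6.00: 16.5, 9.8, 1.4; 10.0: 15.1, 11.9, 2.6; 20.0: 13.0, 12.1, 2.0; 30.0: 9.2, 15.1, 4.2
- gamma (time / h: target / %, isomer of the product / %, side product / %): 2.00: 18.4, 10.5, 2.2; 6.00: 22.0, 16.3, 1.8; 10.0: 19.3, 15.9, 5.2; 15.0: 19.1, 15.2, 5.3; 25.0: 13.5, 19.1, 6.7; 30.0: 15.4, 22.5, 6.2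
- theta (time / h: target / %, isomer of the product / %, side product / %): 6.00: 9.7, 7.1, 1.5; 12.0: 7.6, 8.4, 3.1; 20.0: 7.9, 7.9, 4.1; 25.0: 5.0, 9.9, 3.1; 30.0: 6.3, 8.9, 4.2

(each reading ± 1 percentage point)

- percent here means starting material units held: one side product counts as two
- the stated concentrations are those of everything mixed, before any reaction; amounts are the same in each set-up
- the numbers in the tables scatter with a standard deviation of 1 percentage point
- the feed brings no volume worth counting
- the earlier runs were made in a closed, stirred flask

- the set-up with the highest share of target in all that became target or isomer of the product or side product, at the outlet or at the end ("none" if the first two lie within 2 percentage points) (summer / dawn / autumn / spring / none)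
- share of target in all that became target or isomer of the product or side product, at the outlet or at the end, summer
- share of target in all that became target or isomer of the product or side product, at the outlet or at the end, dawn
- share of target in all that became target or isomer of the product or side product, at the outlet or at the end, autumn
- share of target in all that became target or isomer of the product or side product, at the outlet or at the end, spring

A bench rule of thumb treats the share of target among the products (the selectivity) as a first-order decay clock. Pooling the zeta and alpha runs, I read that share as 59.9% at the first reading and 31.5% at the last. So the ageing time, in which the share falls by a factor of e, is 42.8 h, a reading that carries the scatter.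

I count one age per flask as fair while products appear over a time short against the ageing time. In the zeta run the total of the readings is level by 10.0 h, a ratio of 0.234. Spring stands beyond that border: its feed lasts 1.17 ageing times, so I average the decay over ages spread evenly from zero to 50.0 h. For autumn I use the tank's exponential spread of ages, which divides the early share by one plus the ratio of mean stay to ageing time.

| Set-up | Ages of the product | My reckoning | Forecast |
|---|---|---|---|
| summer, dawn | one age, counted from the first reading | 19.8% | 18% |
| autumn | exponential, 50 h on average | 27.6% | 27% |
| spring | even, up to 50.0 h | 35.3% | 24% |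

So I commit to spring, whereas the forecast names autumn. For spring it weighed two cases, the first being “If activity dies early, target ages nearly as in batch”.

The flask gives spring as best, with summer and dawn at 21.6%, autumn at 26.1% and spring at 32.3%.

    starting material + partner ⇌ target (K = 3.10 M⁻¹, k = 0.00280 M⁻¹ min⁻¹)
    2 starting material → homo dimer (k = 0.0290 M⁻¹ min⁻¹)
    starting material + partner ⇌ isomer of the product (K = 79.0 M⁻¹, k = 0.00130 M⁻¹ min⁻¹)
    starting material + target → side product (k = 0.00480 M⁻¹ min⁻¹)

The neighbour flask, summer read at 30 h, holds 32.3%; my ageing time reckons that forward to 20.2% at 50 h, against 21.6% stored for summer. In summer the relaxation half-life between starting material with partner and isomer of the product at 50.0 h, 12.1 h by that step alone with both directions together, is short against the run's 50 h. At 50.0 h summer holds 4.94% of target and 13.4% of isomer of the product.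

(The readings were computed for substances that don't exist.)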